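**Retrosynthetic overview**
- The chroman and its (R)-carbinol come last: Jacobsen epoxidation of a 2H-chromene, then one hydrogenolysis that opens the epoxide at the benzylic C–O bond and removes both benzyl ethers.
- The butenolide is closed from an α-hydroxy-β-keto ester and a methoxyacetyl unit (O-acylation, intramolecular aldol condensation).
- The quaternary (S)-carbinol and its bond to the aryl ketone carbon come from the key step, an enantioselective anionic 1,2-aroyl shift from O to C (Chan rearrangement) of an O-aroyl 3-aryl-lactate.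
- That ester comes from an aryl bromide, CO and the 3-aryl-lactate; the lactate from a chromenyl Grignard reagent and methyl glycidate; the chromene from 4-bromophenol and prenal; the aryl bromide from catechol.
- Ring order: 2H-chromene (step 1), butenolide (step 8), epoxide (step 9), chroman (step 10).

Assumption: the sense of induction of the new step 6 cannot be predicted; the route is written for the amide enantiomer that proves to give the (S)-product. Racemic methyl glycidate is used because that centre is erased at the enolate stage.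

**Step 1**
Reactants: 1 4-bromophenol; 2 3-methylbut-2-enal
Product: 4 6-bromo-2,2-dimethyl-2H-chromene, via benzodioxaborin 3 (not isolated)
Conditions: PhB(OH)2 (1.0 equiv), AcOH (cat.), toluene, reflux, Dean–Stark
Reagents that add atoms: none
Why: Boronate-templated ortho-hydroxyalkylation of the phenol by the enal gives 3, which on heating fragments to an ortho-quinone methide that closes by oxa-6π-electrocyclisation (phenol–enal chromene annulation); no stereocentre.

**Step 2**
Reactants: 4 6-bromo-2,2-dimethyl-2H-chromene; 5 methyl oxirane-2-carboxylate (racemic)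
Product: 7 methyl 3-(2,2-dimethyl-2H-chromen-6-yl)-2-hydroxypropanoate (racemic), via arylmagnesium bromide 6 (not isolated)
Conditions: Mg, THF, 50 °C; then CuI (10 mol%), 5, THF, −40 → −20 °C; aq. NH4Cl
Reagents that add atoms: none
Why: Cu-catalysed Grignard opening of the glycidate at its unsubstituted CH2 carbon (SN2) outruns ester addition at low temperature and gives the 3-aryl-lactate; its carbinol centre is racemic and is erased in step 6.

**Step 3**
Reactants: 8 catechol
Product: 9 1,2-bis(benzyloxy)benzene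
Conditions: BnBr (2.2 equiv), K2CO3, DMF, 60 °C
Reagents that add atoms: benzyl bromide, BrCc1ccccc1
Why: Williamson etherification protects both phenols as benzyl ethers, which survive the strong bases used later and leave in the final hydrogenolysis.

**Step 4**
Reactants: 9 1,2-bis(benzyloxy)benzene
Product: 10 4-bromo-1,2-bis(benzyloxy)benzene
Conditions: NBS (1.05 equiv), MeCN, 0 °C → rt
Reagents that add atoms: N-bromosuccinimide, O=C1CCC(=O)N1Br
Why: Electrophilic aromatic bromination goes para to one alkoxy group of the symmetrical diether, so a single monobromide forms.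

**Step 5**
Reactants: 7 methyl 3-(2,2-dimethyl-2H-chromen-6-yl)-2-hydroxypropanoate; 10 4-bromo-1,2-bis(benzyloxy)benzene
Product: 11 methyl 2-{[3,4-bis(benzyloxy)benzoyl]oxy}-3-(2,2-dimethyl-2H-chromen-6-yl)propanoate (racemic)
Conditions: Pd(OAc)2 (3 mol%), Xantphos (4.5 mol%), CO (1 atm), Et3N (3 equiv), DMAP (0.2 equiv), toluene, 90 °C
Reagents that add atoms: carbon monoxide, [C-]#[O+]
Why: Pd-catalysed alkoxycarbonylation (oxidative addition of 10, CO insertion, alcoholysis of the aroyl–Pd species by the secondary OH of 7 with DMAP as acyl-transfer co-catalyst) joins the two halves as the ester needed for the rearrangement.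

**Step 6 (key step)**
Reactants: 11 methyl 2-{[3,4-bis(benzyloxy)benzoyl]oxy}-3-(2,2-dimethyl-2H-chromen-6-yl)propanoate
Product: 13 methyl (2S)-3-[3,4-bis(benzyloxy)phenyl]-2-[(2,2-dimethyl-2H-chromen-6-yl)methyl]-2-hydroxy-3-oxopropanoate, via lithium enolate 12 (not isolated)
Conditions: C2-symmetric bis(1-phenylethyl)amine (2.4 equiv; whichever enantiomer delivers (S)-13), n-BuLi (2.3 equiv), LiCl (2.4 equiv), THF, −78 °C, giving LiN[CH(CH3)Ph]2; then 11, −78 → −40 °C; AcOH, −78 °C
Reagents that add atoms: none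
Why: Proposed new method: an enantioselective Chan rearrangement in which the chiral amide LiN[CH(CH3)Ph]2 deprotonates 11 to enolate 12, which stays in a LiCl-bridged mixed aggregate with the chiral amide and amine, so that the enolate carbon adds to the Li-activated aroyl C=O on one face (3-exo-trig, oxiranyl alkoxide) and ring opening completes the O-to-C 1,2-aroyl shift, forming the C–C bond and the (S)-quaternary carbinol as a chelated lithium alkoxide that is far less basic than the enolate; the closest known reactions are the racemic Chan rearrangement with LiN(CHMe2)2 and enantioselective alkylations and Wittig rearrangements of lithium enolates held in chiral lithium amide mixed aggregates.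

**Step 7**
Reactants: 13 methyl (2S)-3-[3,4-bis(benzyloxy)phenyl]-2-[(2,2-dimethyl-2H-chromen-6-yl)methyl]-2-hydroxy-3-oxopropanoate; 14 methoxyacetyl chloride
Product: 15 methyl (2S)-3-[3,4-bis(benzyloxy)phenyl]-2-[(2,2-dimethyl-2H-chromen-6-yl)methyl]-2-[(methoxyacetyl)oxy]-3-oxopropanoate
Conditions: pyridine (3 equiv), DMAP (0.1 equiv), CH2Cl2, 0 °C
Reagents that add atoms: none
Why: Nucleophile-catalysed O-acylation of the acidic tertiary alcohol under weakly basic, cold conditions installs the two carbons and the methoxy group of the lactone without breaking any bond at the quaternary centre.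

**Step 8**
Reactants: 15 methyl (2S)-3-[3,4-bis(benzyloxy)phenyl]-2-[(2,2-dimethyl-2H-chromen-6-yl)methyl]-2-[(methoxyacetyl)oxy]-3-oxopropanoate
Product: 18 methyl (2S)-3-[3,4-bis(benzyloxy)phenyl]-2-[(2,2-dimethyl-2H-chromen-6-yl)methyl]-4-methoxy-5-oxo-2,5-dihydrofuran-2-carboxylate, via lithium aldolate 16 (not isolated), via tertiary mesylate 17 (not isolated)
Conditions: LiN(SiMe3)2 (1.2 equiv), THF, −78 °C; then MsCl (1.5 equiv), Et3N (4 equiv), −78 → 0 °C
Reagents that add atoms: none
Why: Intramolecular aldol condensation, in which the methoxyacetate enolate adds 5-exo to the aryl ketone and the tertiary benzylic aldolate is trapped as a mesylate that eliminates at once to the conjugated tetrasubstituted alkene, closes the butenolide; the quaternary centre is not enolisable and stays (S).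

**Step 9**
Reactants: 18 methyl (2S)-3-[3,4-bis(benzyloxy)phenyl]-2-[(2,2-dimethyl-2H-chromen-6-yl)methyl]-4-methoxy-5-oxo-2,5-dihydrofuran-2-carboxylate
Product: 19 methyl (2S)-3-[3,4-bis(benzyloxy)phenyl]-2-{[(3R,4R)-3,4-epoxy-2,2-dimethyl-3,4-dihydro-2H-chromen-6-yl]methyl}-4-methoxy-5-oxo-2,5-dihydrofuran-2-carboxylate
Conditions: [(R,R)-N,N'-bis(3,5-di-tert-butylsalicylidene)cyclohexane-1,2-diaminato]manganese chloride (5 mol%), mCPBA (2 equiv), N-methylmorpholine N-oxide (5 equiv), CH2Cl2, −78 °C
Reagents that add atoms: 3-chloroperbenzoic acid, OOC(=O)c1cccc(Cl)c1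
Why: Jacobsen–Katsuki epoxidation, for which 2,2-dimethylchromenes are the best substrate class and the (R,R)-salen catalyst gives the (3R,4R)-epoxide under catalyst control, sets the chroman stereocentre, while the hindered push–pull butenolide alkene does not react.

**Step 10**
Reactants: 19 methyl (2S)-3-[3,4-bis(benzyloxy)phenyl]-2-{[(3R,4R)-3,4-epoxy-2,2-dimethyl-3,4-dihydro-2H-chromen-6-yl]methyl}-4-methoxy-5-oxo-2,5-dihydrofuran-2-carboxylate
Product: 20 methyl (2S)-3-(3,4-dihydroxyphenyl)-2-{[(3R)-3-hydroxy-2,2-dimethyl-3,4-dihydro-2H-chromen-6-yl]methyl}-4-methoxy-5-oxo-2,5-dihydrofuran-2-carboxylate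
Conditions: H2 (1 atm), 10% Pd/C, EtOAc, rt
Reagents that add atoms: none
Why: Catalytic hydrogenolysis cleaves the benzylic C4–O bond of the epoxide (the C3–O bond is untouched, so the carbinol stays R) and both benzyl ethers in one operation, while the tetrasubstituted butenolide alkene, the methyl ester and the enol ether are inert.

**Compound list**
1 | 4-bromophenol | Oc1ccc(Br)cc1 | starting material
2 | 3-methylbut-2-enal | CC(C)=CC=O | starting material
3 | 6-bromo-4-(2-methylprop-1-en-1-yl)-2-phenyl-4H-1,3,2-benzodioxaborinine (racemic) | CC(C)=CC1OB(c2ccccc2)Oc2ccc(Br)cc12 | intermediate (not isolated)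
4 | 6-bromo-2,2-dimethyl-2H-chromene | CC1(C)C=Cc2cc(Br)ccc2O1 | intermediate
5 | methyl oxirane-2-carboxylate (racemic) | COC(=O)C1CO1 | starting material
6 | (2,2-dimethyl-2H-chromen-6-yl)magnesium bromide | CC1(C)C=Cc2cc([Mg]Br)ccc2O1 | intermediate (not isolated)
7 | methyl 3-(2,2-dimethyl-2H-chromen-6-yl)-2-hydroxypropanoate (racemic) | COC(=O)C(O)Cc1ccc2OC(C)(C)C=Cc2c1 | intermediate
8 | catechol | Oc1ccccc1O | starting material
9 | 1,2-bis(benzyloxy)benzene | C(Oc1ccccc1OCc1ccccc1)c1ccccc1 | intermediate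
10 | 4-bromo-1,2-bis(benzyloxy)benzene | Brc1ccc(OCc2ccccc2)c(OCc2ccccc2)c1 | intermediate
11 | methyl 2-{[3,4-bis(benzyloxy)benzoyl]oxy}-3-(2,2-dimethyl-2H-chromen-6-yl)propanoate (racemic) | COC(=O)C(Cc1ccc2OC(C)(C)C=Cc2c1)OC(=O)c1ccc(OCc2ccccc2)c(OCc2ccccc2)c1 | intermediate
12 | lithium enolate of 11 (lithium 2-{[3,4-bis(benzyloxy)benzoyl]oxy}-3-(2,2-dimethyl-2H-chromen-6-yl)-1-methoxyprop-1-en-1-olate) | [Li+].COC([O-])=C(Cc1ccc2OC(C)(C)C=Cc2c1)OC(=O)c1ccc(OCc2ccccc2)c(OCc2ccccc2)c1 | intermediate (not isolated)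
13 | methyl (2S)-3-[3,4-bis(benzyloxy)phenyl]-2-[(2,2-dimethyl-2H-chromen-6-yl)methyl]-2-hydroxy-3-oxopropanoate | COC(=O)[C@](O)(Cc1ccc2OC(C)(C)C=Cc2c1)C(=O)c1ccc(OCc2ccccc2)c(OCc2ccccc2)c1 | intermediate
14 | methoxyacetyl chloride | COCC(=O)Cl | starting material
15 | methyl (2S)-3-[3,4-bis(benzyloxy)phenyl]-2-[(2,2-dimethyl-2H-chromen-6-yl)methyl]-2-[(methoxyacetyl)oxy]-3-oxopropanoate | COC(=O)[C@](OC(=O)COC)(Cc1ccc2OC(C)(C)C=Cc2c1)C(=O)c1ccc(OCc2ccccc2)c(OCc2ccccc2)c1 | intermediate
16 | lithium (2S)-3-[3,4-bis(benzyloxy)phenyl]-2-[(2,2-dimethyl-2H-chromen-6-yl)methyl]-4-methoxy-2-(methoxycarbonyl)-5-oxotetrahydrofuran-3-olate (diastereomer mixture at C3 and C4) | [Li+].COC(=O)[C@@]1(Cc2ccc3OC(C)(C)C=Cc3c2)OC(=O)C(OC)C1([O-])c1ccc(OCc2ccccc2)c(OCc2ccccc2)c1 | intermediate (not isolated)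
17 | methyl (2S)-3-[3,4-bis(benzyloxy)phenyl]-2-[(2,2-dimethyl-2H-chromen-6-yl)methyl]-4-methoxy-3-[(methylsulfonyl)oxy]-5-oxotetrahydrofuran-2-carboxylate (diastereomer mixture at C3 and C4) | COC(=O)[C@@]1(Cc2ccc3OC(C)(C)C=Cc3c2)OC(=O)C(OC)C1(OS(C)(=O)=O)c1ccc(OCc2ccccc2)c(OCc2ccccc2)c1 | intermediate (not isolated)
18 | methyl (2S)-3-[3,4-bis(benzyloxy)phenyl]-2-[(2,2-dimethyl-2H-chromen-6-yl)methyl]-4-methoxy-5-oxo-2,5-dihydrofuran-2-carboxylate | COC(=O)[C@@]1(Cc2ccc3OC(C)(C)C=Cc3c2)OC(=O)C(OC)=C1c1ccc(OCc2ccccc2)c(OCc2ccccc2)c1 | intermediate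
19 | methyl (2S)-3-[3,4-bis(benzyloxy)phenyl]-2-{[(3R,4R)-3,4-epoxy-2,2-dimethyl-3,4-dihydro-2H-chromen-6-yl]methyl}-4-methoxy-5-oxo-2,5-dihydrofuran-2-carboxylate | COC(=O)[C@@]1(Cc2ccc3OC(C)(C)[C@@H]4O[C@@H]4c3c2)OC(=O)C(OC)=C1c1ccc(OCc2ccccc2)c(OCc2ccccc2)c1 | intermediate
20 | methyl (2S)-3-(3,4-dihydroxyphenyl)-2-{[(3R)-3-hydroxy-2,2-dimethyl-3,4-dihydro-2H-chromen-6-yl]methyl}-4-methoxy-5-oxo-2,5-dihydrofuran-2-carboxylate | COC(=O)[C@@]1(Cc2ccc3c(c2)C[C@@H](O)C(C)(C)O3)OC(=O)C(OC)=C1c1ccc(O)c(O)c1 | target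

**Totals**
Total step count: 10. Longest linear sequence: 8 steps (steps 1, 2, 5, 6, 7, 8, 9, 10 from 4-bromophenol).

**Three steps most likely to fail**

Step 6 (the proposed new step). The enantioselectivity of the aggregate-controlled 1,2-aroyl shift is unproven. The fallback sets out from 7 and 10 and comes back at 13, using known chemistry with no rearrangement. Compound 7 is oxidised with Dess–Martin periodinane (CH2Cl2, NaHCO3) to methyl 3-(2,2-dimethyl-2H-chromen-6-yl)-2-oxopropanoate F1. Compound 10 is converted by bromine–lithium exchange (n-BuLi, THF, −78 °C) into [3,4-bis(benzyloxy)phenyl]lithium F2, which is quenched with DMF to give 3,4-bis(benzyloxy)benzaldehyde F3. F3 and F1 are then joined in the known N-heterocyclic-carbene-catalysed enantioselective cross-benzoin reaction of aldehydes with α-keto esters (chiral aminoindanol-derived N-pentafluorophenyl triazolium salt, diisopropylethylamine, CH2Cl2). The Breslow intermediate of F3 adds to the ketone of F1 and gives 13 directly, with the catalyst enantiomer chosen for the (S)-product.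

Step 8. The ester enolate could attack the neighbouring methyl ester (Dieckmann closure to a tetronic acid) instead of the electron-rich aryl ketone. The fallback sets out from 13 and comes back at 18. Compound 13 is esterified with 2-(diethoxyphosphoryl)-2-methoxyacetic acid (DCC, DMAP, CH2Cl2) to methyl (2S)-3-[3,4-bis(benzyloxy)phenyl]-2-{[(diethoxyphosphoryl)(methoxy)acetyl]oxy}-2-[(2,2-dimethyl-2H-chromen-6-yl)methyl]-3-oxopropanoate F4. An intramolecular Horner–Wadsworth–Emmons olefination (LiCl, DBU, MeCN, rt) then closes the ring; the phosphonate carbanion reacts only with the ketone and the alkene forms irreversibly.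

Step 5. Carbonylative coupling with only one equivalent of a hindered, weakly nucleophilic α-hydroxy ester may be slow. The fallback sets out from 10 and 7 and comes back at 11. Compound 10 is converted with Mg (THF) into [3,4-bis(benzyloxy)phenyl]magnesium bromide F5, which is carboxylated with CO2 and acidified to 3,4-bis(benzyloxy)benzoic acid F6. A Steglich esterification of F6 with 7 (DCC, DMAP, CH2Cl2) gives 11.

**Further compounds**
F1 | step 6 | methyl 3-(2,2-dimethyl-2H-chromen-6-yl)-2-oxopropanoate | COC(=O)C(=O)Cc1ccc2OC(C)(C)C=Cc2c1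
F2 | step 6 | [3,4-bis(benzyloxy)phenyl]lithium | [Li]c1ccc(OCc2ccccc2)c(OCc2ccccc2)c1
F3 | step 6 | 3,4-bis(benzyloxy)benzaldehyde | O=Cc1ccc(OCc2ccccc2)c(OCc2ccccc2)c1
F4 | step 8 | methyl (2S)-3-[3,4-bis(benzyloxy)phenyl]-2-{[(diethoxyphosphoryl)(methoxy)acetyl]oxy}-2-[(2,2-dimethyl-2H-chromen-6-yl)methyl]-3-oxopropanoate | COC(=O)[C@](OC(=O)C(OC)P(=O)(OCC)OCC)(Cc1ccc2OC(C)(C)C=Cc2c1)C(=O)c1ccc(OCc2ccccc2)c(OCc2ccccc2)c1
F5 | step 5 | [3,4-bis(benzyloxy)phenyl]magnesium bromide | Br[Mg]c1ccc(OCc2ccccc2)c(OCc2ccccc2)c1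
F6 | step 5 | 3,4-bis(benzyloxy)benzoic acid | OC(=O)c1ccc(OCc2ccccc2)c(OCc2ccccc2)c1
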